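## Retrosynthetic overview

- **Feature.** On ring C of the upper (guibourtinidol) unit, H-2, O-3 and H-4 all lie on the β face. Ring B (at C2) and ring D (at C4) lie on the α face. These three β atoms are exactly what a flat 4-arylflavylium ion lacks.
- **Strategy.** No chiral flavan-3-ol electrophile is coupled. C4, C3 and C2 are written onto an aromatic pyrylium ring C after the C4–C8 bond exists. Hydride goes to C4 under a chiral counter-anion (master centre), then H–B adds syn across C2=C3, anti to ring D.
- **C4–C8 bond.** The 8-lithiated lower unit adds 1,2 to C4=O of commercial 7,4'-dihydroxyflavone (as its dibenzyl ether). The 5-deoxy ring A (C5–H) keeps this carbonyl accessible.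
- **Lower unit (rings D/E/F).** The same logic is carried out by an enzyme. An anthocyanidin reductase turns flat pelargonidin into the 2,3-cis (2R,3R)-flavan-3-ol.
- **Ring order.** No ring is closed in the route, since all six rings are bought in two flat flavonoids. Ring F is dearomatised first (step 1) and ring C last (steps 7 and 8).

Key step: step 7

Assumption: the sense of induction of a BINOL phosphate on this new cation cannot be derived safely from models, so TRIP is used as the antipode that sends hydride to the Re (β) face of C4; both antipodes are commercial.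

## Route

Step 1
Reactants: 1 pelargonidin chloride (3,5,7,4'-tetrahydroxyflavylium chloride)
Product: 2 (−)-epiafzelechin [(2R,3R)-2-(4-hydroxyphenyl)chromane-3,5,7-triol; 2,3-cis]
Conditions: recombinant anthocyanidin reductase (ANR, the one from a screening panel that gives the (2R,3R) product), NADP+ (cat.), glucose dehydrogenase, D-glucose (2.5 equiv), KPi buffer pH 6.5 / 5% MeOH, 30 °C, N2, slow feed of 1
Reagents that add atoms: none
Why: This is the native reaction of the enzyme class anthocyanidin reductase on one of its natural substrates: two NADPH-dependent hydride transfers and one protonation turn the flat flavylium ring F into the 2,3-cis-flavan-3-ol, and the active site of the chosen enzyme fixes both new centres as (2R,3R).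

Step 2
Reactants: 2 (−)-epiafzelechin
Product: 3 5,7,4'-tri-O-benzyl-(−)-epiafzelechin (free 3-OH)
Conditions: BnBr (3.3 equiv), K2CO3, DMF, 0 °C → rt, Ar
Reagents that add atoms: benzyl bromide, BrCc1ccccc1
Why: Williamson etherification in which K2CO3 deprotonates only the three phenols and not the secondary 3-OH, and the low temperature avoids base-induced epimerisation at C2 of the 2,3-cis unit.

Step 3
Reactants: 3 5,7,4'-tri-O-benzyl-(−)-epiafzelechin
Product: 4 8-bromo-5,7,4'-tri-O-benzyl-(−)-epiafzelechin
Conditions: NBS (1.0 equiv), CH2Cl2, −78 → 0 °C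
Reagents that add atoms: N-bromosuccinimide, O=C1CCC(=O)N1Br
Why: Electrophilic aromatic bromination: ring D is the most electron-rich ring and C8 reacts ahead of C6 in 5,7-di-O-benzylated flavan-3-ols, so one equivalent of NBS marks exactly the carbon that will carry the interflavan bond without touching a stereocentre.

Step 4
Reactants: 4 8-bromo-5,7,4'-tri-O-benzyl-(−)-epiafzelechin
Product: 5 8-bromo-3,5,7,4'-tetra-O-benzyl-(−)-epiafzelechin
Conditions: NaH, BnBr, DMF, 0 °C → rt
Reagents that add atoms: benzyl bromide, BrCc1ccccc1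
Why: Williamson etherification of the secondary alkoxide removes the only acidic proton before the lithiation, and the benzyl group falls in the final hydrogenolysis, so no extra deprotection step arises.

Step 5
Reactants: 6 7,4'-dihydroxyflavone
Product: 7 7,4'-bis(benzyloxy)flavone
Conditions: BnBr (2.3 equiv), K2CO3, DMF, 60 °C
Reagents that add atoms: benzyl bromide, BrCc1ccccc1
Why: Williamson etherification of the two phenols of an achiral, base-stable flavone.

Step 6
Reactants: 5 8-bromo-3,5,7,4'-tetra-O-benzyl-(−)-epiafzelechin; 7 7,4'-bis(benzyloxy)flavone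
Product: 9 tertiary carbinol 4-(3,5,7,4'-tetra-O-benzylepiafzelechin-8-yl)-7,4'-bis(benzyloxy)flav-2-en-4-ol (both C4 epimers), via aryllithium of the lower unit 8 (not isolated)
Conditions: 5, n-BuLi (1.05 equiv), THF, −78 °C; then 7 in THF, −78 → 0 °C; H2O quench; filtration through basic alumina (1% Et3N), used at once
Reagents that add atoms: n-butyllithium (its lithium is found only in 8), [Li]CCCC
Why: Bromine–lithium exchange and 1,2-addition of the aryllithium to the 4-pyranone carbonyl is the classical entry to 4-substituted flavylium salts; C2 is blocked by ring B, there is no enolisable α-hydrogen, the 5-deoxy ring A leaves the peri side of C4 open, and the new C4 centre may form unselectively because step 7 erases it.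

Step 7
Reactants: 9 tertiary carbinol (both C4 epimers)
Product: 11 (4S)-4α-(3,5,7,4'-tetra-O-benzylepiafzelechin-8-yl)-7,4'-bis(benzyloxy)flav-2-ene (4H-chromene; H-4 β), via 4-arylflavylium phosphate ion pair 10 (not isolated)
Conditions: TRIP [3,3'-bis(2,4,6-triisopropylphenyl)-BINOL hydrogen phosphate] (10 mol %, antipode chosen for the (4S)-flav-2-ene), Hantzsch ester (diethyl 1,4-dihydro-2,6-dimethylpyridine-3,5-dicarboxylate, 1.2 equiv), 4 Å MS, CH2Cl2–toluene, −40 °C, dark, Ar
Reagents that add atoms: none
Why: The chiral acid ionises both C4 epimers of 9 with loss of water to one and the same planar 2,4-diaryl-1-benzopyrylium (flavylium) cation 10, whose phosphate counter-ion also binds the N–H of the Hantzsch ester, and hydride then passes irreversibly to C4. The closest known reaction type is the asymmetric counter-anion-directed (ion-pair) transfer hydrogenation of 2,4-disubstituted benzopyrylium ions to 4H-chromenes with Hantzsch esters. No ring is closed: the aromatic pyrylium ring C is dearomatised to the 4H-pyran, and the step is stereoconvergent because the stereocentre made at random in step 6 is erased in 10. The one new stereocentre, C4 (S; H-4 β; ring D α), is controlled by the chiral phosphate, which must open the Re (β) face of C4; the stereocentres of ring F lie four and five bonds away, so catalyst control is expected, and the new C–H bond cannot re-ionise under acid, so the kinetic ratio is kept. The step needs C4 over C2 regioselectivity, which the soft hydride donor and the retained conjugation of the C2=C3 enol ether with ring B should secure, and hydride that strays to C2 on the same β face would still give an isomer that step 8 carries to the same product. Chemoselectivity rests on the substrate: every phenol of ring D is benzylated, so no oxygen can add to C2 to give a bridged ketal, and sieves plus only a slight excess of hydride donor hold back hydration and over-reduction of the enol ether.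

Step 8
Reactants: 11 (4S)-4-arylflav-2-ene
Product: 13 hexabenzyl ether 7,4'-di-O-benzylguibourtinidol-(4α→8)-3,5,7,4'-tetra-O-benzylepiafzelechin (upper unit 2R 3S 4S; free 3-OH; lower unit 2R 3R), via 3β-borylflavan 12 (not isolated)
Conditions: BH3·THF (3 equiv), THF, 0 °C → rt; then aq NaOH, H2O2, 0 °C
Reagents that add atoms: hydrogen peroxide, OO; borane (as its THF complex; its boron is found only in 12), B
Why: Hydroboration–oxidation of a flav-2-ene (cyclic aryl enol ether): O1 and ring B polarise C2=C3 so that boron goes to C3, borane approaches the β face anti to the pseudo-axial 4α-aryl group, syn addition puts H-2 and B-3 both β (ring B α), and oxidation with retention gives the 3β-OH, that is the 2,3-trans-3,4-trans array.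

Step 9
Reactants: 13 hexabenzyl ether
Product: 14 guibourtinidol-(4α→8)-epiafzelechin (target CNP0110462.3)
Conditions: H2 (1 atm), 20% Pd(OH)2/C, THF–MeOH 1:1, rt
Reagents that add atoms: none
Why: Hydrogenolysis of five aryl benzyl ethers and one alkyl benzyl ether under neutral conditions leaves both C2–O1 bonds, the C4–C8 bond and the base-sensitive 2,3-cis lower unit untouched.

## Compound list

1 | pelargonidin chloride (3,5,7,4'-tetrahydroxyflavylium chloride, achiral) | [Cl-].Oc1ccc(cc1)-c1[o+]c2cc(O)cc(O)c2cc1O | starting material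
2 | (−)-epiafzelechin, (2R,3R), 2,3-cis | Oc1cc(O)c2c(c1)O[C@H](c1ccc(O)cc1)[C@H](O)C2 | intermediate
3 | 5,7,4'-tri-O-benzyl-(−)-epiafzelechin, (2R,3R), free 3-OH | C(c1ccccc1)Oc1cc(OCc2ccccc2)c2c(c1)O[C@H](c1ccc(OCc3ccccc3)cc1)[C@H](O)C2 | intermediate
4 | 8-bromo-5,7,4'-tri-O-benzyl-(−)-epiafzelechin, (2R,3R) | Brc1c(OCc2ccccc2)cc(OCc2ccccc2)c2c1O[C@H](c1ccc(OCc3ccccc3)cc1)[C@H](O)C2 | intermediate
5 | 8-bromo-3,5,7,4'-tetra-O-benzyl-(−)-epiafzelechin, (2R,3R) | Brc1c(OCc2ccccc2)cc(OCc2ccccc2)c2c1O[C@H](c1ccc(OCc3ccccc3)cc1)[C@H](OCc1ccccc1)C2 | intermediate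
6 | 7,4'-dihydroxyflavone | O=c1cc(-c2ccc(O)cc2)oc2cc(O)ccc12 | starting material
7 | 7,4'-bis(benzyloxy)flavone | O=c1cc(-c2ccc(OCc3ccccc3)cc2)oc2cc(OCc3ccccc3)ccc12 | intermediate
8 | 8-lithio-3,5,7,4'-tetra-O-benzylepiafzelechin (not isolated) | [Li]c1c(OCc2ccccc2)cc(OCc2ccccc2)c2c1O[C@H](c1ccc(OCc3ccccc3)cc1)[C@H](OCc1ccccc1)C2 | intermediate
9 | 4-(3,5,7,4'-tetra-O-benzylepiafzelechin-8-yl)-7,4'-bis(benzyloxy)flav-2-en-4-ol, both C4 epimers | OC1(C=C(c2ccc(OCc3ccccc3)cc2)Oc2cc(OCc3ccccc3)ccc12)c1c(OCc2ccccc2)cc(OCc2ccccc2)c2c1O[C@H](c1ccc(OCc3ccccc3)cc1)[C@H](OCc1ccccc1)C2 | intermediate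
10 | 4-(3,5,7,4'-tetra-O-benzylepiafzelechin-8-yl)-7,4'-bis(benzyloxy)flavylium cation, paired with the TRIP phosphate anion (cation drawn; not isolated) | c1(cc(-c2ccc(OCc3ccccc3)cc2)[o+]c2cc(OCc3ccccc3)ccc12)-c1c(OCc2ccccc2)cc(OCc2ccccc2)c2c1O[C@H](c1ccc(OCc3ccccc3)cc1)[C@H](OCc1ccccc1)C2 | intermediate
11 | (4S)-4α-(3,5,7,4'-tetra-O-benzylepiafzelechin-8-yl)-7,4'-bis(benzyloxy)flav-2-ene, H-4 β | [C@@H]1(C=C(c2ccc(OCc3ccccc3)cc2)Oc2cc(OCc3ccccc3)ccc12)c1c(OCc2ccccc2)cc(OCc2ccccc2)c2c1O[C@H](c1ccc(OCc3ccccc3)cc1)[C@H](OCc1ccccc1)C2 | intermediate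
12 | 3β-boryl (BH2) flavan with 2α-aryl and 4α-aryl groups, hexabenzyl ether (not isolated) | C(c1ccccc1)Oc1ccc([C@H]2Oc3cc(OCc4ccccc4)ccc3[C@@H](c3c(OCc4ccccc4)cc(OCc4ccccc4)c4c3O[C@H](c3ccc(OCc5ccccc5)cc3)[C@H](OCc3ccccc3)C4)[C@@H]2B)cc1 | intermediate
13 | 7,4'-di-O-benzylguibourtinidol-(4α→8)-3,5,7,4'-tetra-O-benzylepiafzelechin; upper (2R,3S,4S), free 3-OH; lower (2R,3R) | C(c1ccccc1)Oc1ccc([C@H]2Oc3cc(OCc4ccccc4)ccc3[C@@H](c3c(OCc4ccccc4)cc(OCc4ccccc4)c4c3O[C@H](c3ccc(OCc5ccccc5)cc3)[C@H](OCc3ccccc3)C4)[C@@H]2O)cc1 | intermediate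
14 | guibourtinidol-(4α→8)-epiafzelechin; upper (2R,3S,4S), lower (2R,3R) | Oc1ccc([C@H]2Oc3cc(O)ccc3[C@@H](c3c(O)cc(O)c4c3O[C@H](c3ccc(O)cc3)[C@H](O)C4)[C@@H]2O)cc1 | target

## Step count and risks

- Total step count: 9.
- Longest linear sequence: 8 steps (1, 2, 3, 4, 6, 7, 8, 9).

### Steps most likely to fail

**Step 7.**
- What may go wrong:
  - The large cation may sit loosely on the phosphate, so facial discrimination could be poor or be overridden by the lower unit.
  - Hydride transfer to C4 may be slowed by the two ortho oxygens of ring D, so attack at C2 or over-reduction of the enol ether could compete.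
- Fallback (sets out from 5, comes back at 12): the master centre is moved from C4 to C2 and is set before the union.
  - Commercial 7-hydroxychromone is benzylated to 7-(benzyloxy)chromen-4-one F1.
  - A rhodium(I)/chiral diene catalysed asymmetric conjugate addition of 4-(benzyloxy)phenylboronic acid, with the ligand antipode that gives the S product, leads to (S)-7,4'-bis(benzyloxy)flavanone F2.
  - The organocerium reagent made from 8 (5, n-BuLi, then CeCl3, which suppresses enolisation and ring opening of the flavanone) adds to C4=O to give the tertiary flavan-4-ol F3.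
  - Mild dehydration (cat. PPTS, sieves, 0 °C) gives the (2S)-4-arylflav-3-ene F4.
  - Borane adds anti to the 2α-aryl group with boron at C3 and hydrogen at C4. This is organoborane 12, and the route goes on as in step 8.

**Step 8.**
- What may go wrong:
  - The C3 organoborane may lose the O1 aryloxide by β-elimination, which opens ring C.
  - Borane may attack only sluggishly next to the bulky C4 substituent.
- Fallback (sets out from 11, comes back at 13): oxygen is added first and hydrogen last.
  - Dimethyldioxirane in CH2Cl2–acetone–MeOH at −40 °C epoxidises the enol ether from the β face to the 2,3-epoxide F5.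
  - Methanol opens F5 in the flask at the ketal carbon to the 2-methoxyflavan-3-ol F6.
  - Et3SiH/BF3·OEt2 at −78 °C then reduces the C2 ketal by axial hydride attack, the reaction type used to turn 1-aryl glycosyl ketals into β-C-aryl glycosides. This places ring B equatorial and gives 13.

**Step 1.**
- What may go wrong:
  - Hydration and decay of the flavylium ion at near-neutral pH compete with the enzyme, so the volumetric productivity may be low.
  - Long incubation may epimerise C2 of the product.
- Fallback (sets out from 1, comes back at 3): chemical reduction followed by resolution.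
  - Hydrogenation over Adams catalyst (H2, PtO2, EtOH) delivers hydrogen to one face and should give the 2,3-cis compound as the racemate, that is 2 together with (+)-epiafzelechin F7.
  - Benzylation as in step 2 gives 3 together with its enantiomer F8.
  - Preparative chiral-phase SFC then provides 3.

## Further compounds

F1 | step 7 | 7-(benzyloxy)chromen-4-one | O=c1ccoc2cc(OCc3ccccc3)ccc12
F2 | step 7 | (S)-7,4'-bis(benzyloxy)flavanone | C(c1ccccc1)Oc1ccc([C@H]2Oc3cc(OCc4ccccc4)ccc3C(=O)C2)cc1
F3 | step 7 | (2S)-4-(3,5,7,4'-tetra-O-benzylepiafzelechin-8-yl)-7,4'-bis(benzyloxy)flavan-4-ol, C4 epimers | C(c1ccccc1)Oc1ccc([C@H]2Oc3cc(OCc4ccccc4)ccc3C(O)(c3c(OCc4ccccc4)cc(OCc4ccccc4)c4c3O[C@H](c3ccc(OCc5ccccc5)cc3)[C@H](OCc3ccccc3)C4)C2)cc1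
F4 | step 7 | (2S)-4-(3,5,7,4'-tetra-O-benzylepiafzelechin-8-yl)-7,4'-bis(benzyloxy)flav-3-ene | C(c1ccccc1)Oc1ccc([C@H]2Oc3cc(OCc4ccccc4)ccc3C(c3c(OCc4ccccc4)cc(OCc4ccccc4)c4c3O[C@H](c3ccc(OCc5ccccc5)cc3)[C@H](OCc3ccccc3)C4)=C2)cc1
F5 | step 8 | 2β,3β-epoxide of 11 | C(c1ccccc1)Oc1ccc([C@@]23Oc4cc(OCc5ccccc5)ccc4[C@@H](c4c(OCc5ccccc5)cc(OCc5ccccc5)c5c4O[C@H](c4ccc(OCc6ccccc6)cc4)[C@H](OCc4ccccc4)C5)[C@@H]2O3)cc1
F6 | step 8 | 2-methoxy-3β-hydroxy-4α-arylflavan (C2 ketal, both anomers) | C(c1ccccc1)Oc1ccc(C2(OC)Oc3cc(OCc4ccccc4)ccc3[C@@H](c3c(OCc4ccccc4)cc(OCc4ccccc4)c4c3O[C@H](c3ccc(OCc5ccccc5)cc3)[C@H](OCc3ccccc3)C4)[C@@H]2O)cc1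
F7 | step 1 | (+)-epiafzelechin, (2S,3S), formed with 2 as the racemate | Oc1cc(O)c2c(c1)O[C@@H](c1ccc(O)cc1)[C@@H](O)C2
F8 | step 1 | 5,7,4'-tri-O-benzyl-(+)-epiafzelechin, (2S,3S), formed with 3 as the racemate | C(c1ccccc1)Oc1cc(OCc2ccccc2)c2c(c1)O[C@@H](c1ccc(OCc3ccccc3)cc1)[C@@H](O)C2
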